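**Retrosynthetic overview**

- Feature: in the flavone half, ring A is a phloroglucinol ring with oxygen on the alternate carbons C5, C7 and C8a and the acyl carbon C4 on C4a. This is the pattern a cinnamoyl-primed tetraketide gives on Claisen folding, so flavone ring A is made by forming its C4a–C8a bond from an open-chain triketo ester.
- Flavanone half, made last: C4–C4a by Friedel–Crafts acylation and O1–C2 by Mitsunobu inversion of an (R)-3-aryl-3-hydroxypropanoate on the C8a phenol; the alcohol comes from an asymmetric transfer hydrogenation.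
- Flavone half: ring C by iodine/pyridine oxidative cyclisation of the 2',4',6'-trihydroxychalcone; ring A by Claisen cyclisation of a cinnamoyl-terminated 3,5,7-triketo methyl ester.
- Triketo ester from the trianion of methyl 3,5-dioxohexanoate and a cinnamoyl Weinreb amide; diaryl ether by SNAr of a 2,6-bis(benzyloxy)-4-(methoxymethoxy)phenol (from 3,5-bis(benzyloxy)phenol through the para-quinone) on 4-fluorobenzaldehyde.
- Ring order: flavone ring A (step 7), flavone ring C (step 8), flavanone ring C (step 16); both rings B and flavanone ring A are bought as arenes.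

Key step: step 7

Remark on the chemistry: the polyketones are drawn as keto forms although they will be largely enolised, and 3,5-bis(benzyloxy)phenol, methyl 3,5-dioxohexanoate, phosphonate 7 and tert-butyl diazoacetate are taken as purchased.

**Route**

Step 1
Reactants: 1 3,5-bis(benzyloxy)phenol
Product: 2 2,6-bis(benzyloxy)-1,4-benzoquinone
Conditions: (KSO3)2NO (2.5 equiv), KH2PO4 (aq), acetone–H2O, rt
Reagents that add atoms: potassium nitrosodisulfonate (KSO3)2NO, [K+].[K+].[O]N(S(=O)(=O)[O-])S(=O)(=O)[O-]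
Why: Teuber oxidation, in which the phenoxyl radical formed by the first nitrosodisulfonate radical is trapped by a second one at the free para carbon between the two benzyloxy groups and loss of imidodisulfonate should give the 2,6-dialkoxy-para-quinone.

Step 2
Reactants: 2 2,6-bis(benzyloxy)-1,4-benzoquinone
Product: 3 2,6-bis(benzyloxy)benzene-1,4-diol
Conditions: Na2S2O4 (aq), EtOAc, rt, N2
Reagents that add atoms: none
Why: Two-electron quinone reduction by Na2S2O4 in a two-phase system should give the hydroquinone, which is used at once because it re-oxidises in air.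

Step 3
Reactants: 3 2,6-bis(benzyloxy)benzene-1,4-diol
Product: 4 2,6-bis(benzyloxy)-4-(methoxymethoxy)phenol
Conditions: MOMCl (1.05 equiv), i-Pr2NEt, CH2Cl2, 0 °C
Reagents that add atoms: chloromethyl methyl ether (MOMCl), COCCl
Why: Williamson-type O-alkylation with one equivalent of MOMCl should take the C4 hydroxyl, which is the more acidic (two meta alkoxy groups) and the unhindered one, whereas the C1 hydroxyl is flanked by and hydrogen-bonded to two benzyloxy groups.

Step 4
Reactants: 4 2,6-bis(benzyloxy)-4-(methoxymethoxy)phenol; 5 4-fluorobenzaldehyde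
Product: 6 4-[2,6-bis(benzyloxy)-4-(methoxymethoxy)phenoxy]benzaldehyde
Conditions: K2CO3, DMF, 100 °C, N2
Reagents that add atoms: none
Why: SNAr through a Meisenheimer complex, in which the para-formyl group activates the fluoride and the electron-rich phenoxide of 4 is nucleophilic enough to react despite its two ortho substituents, while benzyl and MOM ethers are stable to K2CO3.

Step 5
Reactants: 6 4-[2,6-bis(benzyloxy)-4-(methoxymethoxy)phenoxy]benzaldehyde; 7 diethyl {2-[methoxy(methyl)amino]-2-oxoethyl}phosphonate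
Product: 8 (E)-3-{4-[2,6-bis(benzyloxy)-4-(methoxymethoxy)phenoxy]phenyl}-N-methoxy-N-methylprop-2-enamide
Conditions: NaH, THF, 0 °C → rt
Reagents that add atoms: none
Why: Horner–Wadsworth–Emmons olefination with a stabilised phosphonate should give the E-enamide and installs the acyl-transfer group needed in step 6.

Step 6
Reactants: 8 (E)-3-{4-[2,6-bis(benzyloxy)-4-(methoxymethoxy)phenoxy]phenyl}-N-methoxy-N-methylprop-2-enamide; 9 methyl 3,5-dioxohexanoate
Product: 11 methyl (E)-9-{4-[2,6-bis(benzyloxy)-4-(methoxymethoxy)phenoxy]phenyl}-3,5,7-trioxonon-8-enoate, via trilithium dioxohexanoate trianion 10 (not isolated)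
Conditions: 9, LiN(i-Pr)2 (commercial solution, 3.2 equiv), THF, −78 → 0 °C; then 8, −78 → −20 °C; cold dilute HCl/AcOH quench
Reagents that add atoms: none
Why: Polyanion acylation, in which the last-formed C6 carbanion of the trianion is the most nucleophilic site and adds to the Weinreb amide carbonyl (hard lithium carbanion, 1,2- rather than 1,4-addition), and the chelated tetrahedral adduct persists until the quench so that the acidic product never meets unreacted trianion.

Step 7
Reactants: 11 methyl (E)-9-{4-[2,6-bis(benzyloxy)-4-(methoxymethoxy)phenoxy]phenyl}-3,5,7-trioxonon-8-enoate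
Product: 12 (E)-3-{4-[2,6-bis(benzyloxy)-4-(methoxymethoxy)phenoxy]phenyl}-1-(2,4,6-trihydroxyphenyl)prop-2-en-1-one
Conditions: KOH (2 M aq, excess), MeOH, degassed, 0 °C → rt; then 1 M HCl to pH 4, 0 °C
Reagents that add atoms: none
Why: Excess KOH converts 11 into its polyenolate, the C6 carbanion between the C5 and C7 carbonyls adds to the ester carbon C1, methoxide leaves and the cyclohexane-1,3,5-trione enolises to the phloroglucinol, so that the new bond is the later C4a–C8a bond of flavone ring A and the styryl ketone C7 becomes the chalcone carbonyl. The closest known reaction type is the base-mediated biogenetic-type Claisen cyclisation of 7-aryl-3,5,7-triketo esters to acylphloroglucinols, the folding mode of chalcone synthase; here the acyl terminus is a cinnamoyl group, a change of substituent within the same substrate class. The one ring is closed in a 6-(enolendo)-exo-trig mode and no stereocentre is formed, the E alkene being a spectator. The step needs Claisen closure (C6 onto C1) to beat aldol closure (C2 onto C7), lactonisation of the C5 enol oxygen onto C1 to a 4-hydroxy-2-pyrone, and Michael addition to the enone. This should be secured by keeping the methyl ester and not the acid, so that C1 stays an electrophile, and by a large excess of strong base with potassium as counter-ion, so that both diketone units are deprotonated: the C7 carbonyl is then no aldol acceptor and the styryl unit, as part of a dienolate, no Michael acceptor, which leaves the ester carbon as the only electrophile within reach of C6. Ring A carries no further substituent, so there is no regiochemical question, and the benzyl and MOM ethers are inert to KOH.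

Step 8
Reactants: 12 (E)-3-{4-[2,6-bis(benzyloxy)-4-(methoxymethoxy)phenoxy]phenyl}-1-(2,4,6-trihydroxyphenyl)prop-2-en-1-one
Product: 14 2-{4-[2,6-bis(benzyloxy)-4-(methoxymethoxy)phenoxy]phenyl}-5,7-dihydroxy-4H-chromen-4-one, via racemic 5,7-dihydroxyflavanone 13 (not isolated)
Conditions: I2 (1.1 equiv), pyridine, 90 °C, N2
Reagents that add atoms: none
Why: Oxidative flavone synthesis, in which pyridine promotes 6-endo-trig oxa-Michael closure of the 2'-hydroxychalcone to flavanone 13 (closing flavone ring C, any 13 already formed during the work-up of step 7 being converted as well), α-iodination at C3 through the enol and elimination of HI give the C2=C3 bond, and the buffered medium should keep the MOM ether, which unbuffered iodine–DMSO at higher temperature might cleave.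

Step 9
Reactants: 14 2-{4-[2,6-bis(benzyloxy)-4-(methoxymethoxy)phenoxy]phenyl}-5,7-dihydroxy-4H-chromen-4-one
Product: 15 7-(benzyloxy)-2-{4-[2,6-bis(benzyloxy)-4-(methoxymethoxy)phenoxy]phenyl}-5-hydroxy-4H-chromen-4-one
Conditions: BnBr (1.1 equiv), K2CO3, acetone, 50 °C
Reagents that add atoms: benzyl bromide, BrCc1ccccc1
Why: Williamson etherification under weak base should take only the acidic C7 hydroxyl, the C5 hydroxyl being locked in a hydrogen bond to the C4 carbonyl.

Step 10
Reactants: 15 7-(benzyloxy)-2-{4-[2,6-bis(benzyloxy)-4-(methoxymethoxy)phenoxy]phenyl}-5-hydroxy-4H-chromen-4-one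
Product: 16 7-(benzyloxy)-2-{4-[2,6-bis(benzyloxy)-4-hydroxyphenoxy]phenyl}-5-hydroxy-4H-chromen-4-one
Conditions: HCl (3 M aq), MeOH–THF, 50 °C
Reagents that add atoms: none
Why: Acid-catalysed acetal exchange with methanol removes the MOM group, while the aryl benzyl ethers, the diaryl ether and the flavone are stable to dilute HCl.

Step 11
Reactants: 17 4-hydroxybenzaldehyde
Product: 18 benzyl 4-formylphenyl carbonate
Conditions: CbzCl, Et3N, CH2Cl2, 0 °C
Reagents that add atoms: benzyl chloroformate, O=C(Cl)OCc1ccccc1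
Why: O-acylation of the phenol with a chloroformate gives the aryl benzyl carbonate, chosen because it is electron-withdrawing (it disfavours benzylic ionisation in steps 14 to 16) and falls in the final hydrogenolysis.

Step 12
Reactants: 18 benzyl 4-formylphenyl carbonate; 19 tert-butyl diazoacetate
Product: 20 tert-butyl 3-(4-{[(benzyloxy)carbonyl]oxy}phenyl)-3-oxopropanoate
Conditions: SnCl2 (10 mol%), CH2Cl2, rt
Reagents that add atoms: none
Why: Roskamp homologation, in which the SnCl2-activated aldehyde is attacked by the diazo carbon and a 1,2-hydride shift with loss of N2 gives the β-keto ester under conditions that spare the carbonate.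

Step 13
Reactants: 20 tert-butyl 3-(4-{[(benzyloxy)carbonyl]oxy}phenyl)-3-oxopropanoate
Product: 21 tert-butyl (3R)-3-(4-{[(benzyloxy)carbonyl]oxy}phenyl)-3-hydroxypropanoate
Conditions: RuCl[(R,R)-TsDPEN](p-cymene) (1 mol%), HCO2H–Et3N azeotrope, EtOAc, 30 °C
Reagents that add atoms: none
Why: Noyori–Ikariya asymmetric transfer hydrogenation, in which hydride and proton are delivered in an outer-sphere six-membered transition state with the aryl group next to the η6-arene (CH–π attraction), so the (R,R)-TsDPEN catalyst should give the (R)-carbinol with the same facial sense as for aryl methyl ketones.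

Step 14
Reactants: 16 7-(benzyloxy)-2-{4-[2,6-bis(benzyloxy)-4-hydroxyphenoxy]phenyl}-5-hydroxy-4H-chromen-4-one; 21 tert-butyl (3R)-3-(4-{[(benzyloxy)carbonyl]oxy}phenyl)-3-hydroxypropanoate
Product: 22 tert-butyl (3S)-3-{3,5-bis(benzyloxy)-4-[4-(7-benzyloxy-5-hydroxy-4-oxo-4H-chromen-2-yl)phenoxy]phenoxy}-3-(4-{[(benzyloxy)carbonyl]oxy}phenyl)propanoate
Conditions: PPh3, DIAD, THF, 0 °C → rt
Reagents that add atoms: none
Why: Mitsunobu etherification, in which the phenoxide of 16 displaces the oxyphosphonium group of 21 by SN2 with inversion and so sets the future C2 as S, the chelated C5 hydroxyl of the flavone being too poor a nucleophile to compete and the carbonate on ring B holding back an SN1 leak.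

Step 15
Reactants: 22 tert-butyl (3S)-3-{3,5-bis(benzyloxy)-4-[4-(7-benzyloxy-5-hydroxy-4-oxo-4H-chromen-2-yl)phenoxy]phenoxy}-3-(4-{[(benzyloxy)carbonyl]oxy}phenyl)propanoate
Product: 24 (3S)-3-{3,5-bis(benzyloxy)-4-[4-(7-benzyloxy-5-hydroxy-4-oxo-4H-chromen-2-yl)phenoxy]phenoxy}-3-(4-{[(benzyloxy)carbonyl]oxy}phenyl)propanoic acid, via trimethylsilyl ester 23 (not isolated)
Conditions: TMSOTf (excess), 2,6-lutidine, CH2Cl2, 0 °C; aq. citric acid work-up
Reagents that add atoms: none
Why: Silyl triflate-mediated tert-butyl ester cleavage (E1 loss of isobutene from the O-silylated ester, the proton being taken by lutidine) avoids a free tert-butyl cation and strong Brønsted acid next to the electron-rich ring and the benzylic ether, and the silyl ester is hydrolysed on work-up.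

Step 16
Reactants: 24 (3S)-3-{3,5-bis(benzyloxy)-4-[4-(7-benzyloxy-5-hydroxy-4-oxo-4H-chromen-2-yl)phenoxy]phenoxy}-3-(4-{[(benzyloxy)carbonyl]oxy}phenyl)propanoic acid
Product: 26 benzyl 4-[(2S)-5,7-bis(benzyloxy)-6-[4-(7-benzyloxy-5-hydroxy-4-oxo-4H-chromen-2-yl)phenoxy]-4-oxochroman-2-yl]phenyl carbonate, via mixed trifluoroacetic anhydride 25 (not isolated)
Conditions: (CF3CO)2O, CH2Cl2, 0 °C → rt; aq. NaHCO3 work-up
Reagents that add atoms: none
Why: Intramolecular Friedel–Crafts acylation through the mixed trifluoroacetic anhydride closes flavanone ring C (C4–C4a bond, six-membered ring) at one of the two equivalent positions ortho to the ether oxygen, each activated by three oxygen substituents, and the C2 stereocentre is not touched provided the temperature stays low enough to avoid β-elimination of the aryloxy group.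

Step 17
Reactants: 26 benzyl 4-[(2S)-5,7-bis(benzyloxy)-6-[4-(7-benzyloxy-5-hydroxy-4-oxo-4H-chromen-2-yl)phenoxy]-4-oxochroman-2-yl]phenyl carbonate
Product: 27 (2S)-5,7-dihydroxy-6-[4-(5,7-dihydroxy-4-oxo-4H-chromen-2-yl)phenoxy]-2-(4-hydroxyphenyl)chroman-4-one
Conditions: H2 (1 atm), Pd/C (10%), EtOAc–MeOH, rt
Reagents that add atoms: none
Why: Hydrogenolysis over Pd/C cleaves the three benzyl ethers and the benzyl carbonate (which then loses CO2) under neutral conditions that neither open nor epimerise the flavanone, and the reaction is stopped at complete debenzylation so that the flavone C2=C3 bond and the benzylic C2–O1 bond are not reduced.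

**Compound list**

1 | 3,5-bis(benzyloxy)phenol | Oc1cc(OCc2ccccc2)cc(OCc2ccccc2)c1 | starting material
2 | 2,6-bis(benzyloxy)-1,4-benzoquinone | O=C1C=C(OCc2ccccc2)C(=O)C(OCc2ccccc2)=C1 | intermediate
3 | 2,6-bis(benzyloxy)benzene-1,4-diol | Oc1cc(OCc2ccccc2)c(O)c(OCc2ccccc2)c1 | intermediate
4 | 2,6-bis(benzyloxy)-4-(methoxymethoxy)phenol | COCOc1cc(OCc2ccccc2)c(O)c(OCc2ccccc2)c1 | intermediate
5 | 4-fluorobenzaldehyde | O=Cc1ccc(F)cc1 | starting material
6 | 4-[2,6-bis(benzyloxy)-4-(methoxymethoxy)phenoxy]benzaldehyde | O=Cc1ccc(Oc2c(OCc3ccccc3)cc(OCOC)cc2OCc2ccccc2)cc1 | intermediate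
7 | diethyl {2-[methoxy(methyl)amino]-2-oxoethyl}phosphonate | CCOP(=O)(CC(=O)N(C)OC)OCC | starting material
8 | (E)-3-{4-[2,6-bis(benzyloxy)-4-(methoxymethoxy)phenoxy]phenyl}-N-methoxy-N-methylprop-2-enamide | CON(C)C(=O)/C=C/c1ccc(Oc2c(OCc3ccccc3)cc(OCOC)cc2OCc2ccccc2)cc1 | intermediate
9 | methyl 3,5-dioxohexanoate | COC(=O)CC(=O)CC(C)=O | starting material
10 | trilithium trianion of methyl 3,5-dioxohexanoate (carbanions at C2, C4 and C6) | [Li+].[Li+].[Li+].COC(=O)[CH-]C(=O)[CH-]C(=O)[CH2-] | intermediate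
11 | methyl (E)-9-{4-[2,6-bis(benzyloxy)-4-(methoxymethoxy)phenoxy]phenyl}-3,5,7-trioxonon-8-enoate | COC(=O)CC(=O)CC(=O)CC(=O)/C=C/c1ccc(Oc2c(OCc3ccccc3)cc(OCOC)cc2OCc2ccccc2)cc1 | intermediate
12 | (E)-3-{4-[2,6-bis(benzyloxy)-4-(methoxymethoxy)phenoxy]phenyl}-1-(2,4,6-trihydroxyphenyl)prop-2-en-1-one | O=C(/C=C/c1ccc(Oc2c(OCc3ccccc3)cc(OCOC)cc2OCc2ccccc2)cc1)c1c(O)cc(O)cc1O | intermediate
13 | rac-2-{4-[2,6-bis(benzyloxy)-4-(methoxymethoxy)phenoxy]phenyl}-5,7-dihydroxychroman-4-one | O=C1CC(c2ccc(Oc3c(OCc4ccccc4)cc(OCOC)cc3OCc3ccccc3)cc2)Oc2cc(O)cc(O)c21 | intermediate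
14 | 2-{4-[2,6-bis(benzyloxy)-4-(methoxymethoxy)phenoxy]phenyl}-5,7-dihydroxy-4H-chromen-4-one | O=c1cc(-c2ccc(Oc3c(OCc4ccccc4)cc(OCOC)cc3OCc3ccccc3)cc2)oc2cc(O)cc(O)c12 | intermediate
15 | 7-(benzyloxy)-2-{4-[2,6-bis(benzyloxy)-4-(methoxymethoxy)phenoxy]phenyl}-5-hydroxy-4H-chromen-4-one | O=c1cc(-c2ccc(Oc3c(OCc4ccccc4)cc(OCOC)cc3OCc3ccccc3)cc2)oc2cc(OCc3ccccc3)cc(O)c12 | intermediate
16 | 7-(benzyloxy)-2-{4-[2,6-bis(benzyloxy)-4-hydroxyphenoxy]phenyl}-5-hydroxy-4H-chromen-4-one | O=c1cc(-c2ccc(Oc3c(OCc4ccccc4)cc(O)cc3OCc3ccccc3)cc2)oc2cc(OCc3ccccc3)cc(O)c12 | intermediate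
17 | 4-hydroxybenzaldehyde | O=Cc1ccc(O)cc1 | starting material
18 | benzyl 4-formylphenyl carbonate | O=Cc1ccc(OC(=O)OCc2ccccc2)cc1 | intermediate
19 | tert-butyl diazoacetate | CC(C)(C)OC(=O)C=[N+]=[N-] | starting material
20 | tert-butyl 3-(4-{[(benzyloxy)carbonyl]oxy}phenyl)-3-oxopropanoate | CC(C)(C)OC(=O)CC(=O)c1ccc(OC(=O)OCc2ccccc2)cc1 | intermediate
21 | tert-butyl (3R)-3-(4-{[(benzyloxy)carbonyl]oxy}phenyl)-3-hydroxypropanoate | CC(C)(C)OC(=O)C[C@@H](O)c1ccc(OC(=O)OCc2ccccc2)cc1 | intermediate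
22 | tert-butyl (3S)-3-{3,5-bis(benzyloxy)-4-[4-(7-benzyloxy-5-hydroxy-4-oxo-4H-chromen-2-yl)phenoxy]phenoxy}-3-(4-{[(benzyloxy)carbonyl]oxy}phenyl)propanoate | CC(C)(C)OC(=O)C[C@H](Oc1cc(OCc2ccccc2)c(Oc2ccc(-c3cc(=O)c4c(O)cc(OCc5ccccc5)cc4o3)cc2)c(OCc2ccccc2)c1)c1ccc(OC(=O)OCc2ccccc2)cc1 | intermediate
23 | trimethylsilyl ester of acid 24 | C[Si](C)(C)OC(=O)C[C@H](Oc1cc(OCc2ccccc2)c(Oc2ccc(-c3cc(=O)c4c(O)cc(OCc5ccccc5)cc4o3)cc2)c(OCc2ccccc2)c1)c1ccc(OC(=O)OCc2ccccc2)cc1 | intermediate
24 | (3S)-3-{3,5-bis(benzyloxy)-4-[4-(7-benzyloxy-5-hydroxy-4-oxo-4H-chromen-2-yl)phenoxy]phenoxy}-3-(4-{[(benzyloxy)carbonyl]oxy}phenyl)propanoic acid | OC(=O)C[C@H](Oc1cc(OCc2ccccc2)c(Oc2ccc(-c3cc(=O)c4c(O)cc(OCc5ccccc5)cc4o3)cc2)c(OCc2ccccc2)c1)c1ccc(OC(=O)OCc2ccccc2)cc1 | intermediate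
25 | mixed anhydride of acid 24 and trifluoroacetic acid | O=C(C[C@H](Oc1cc(OCc2ccccc2)c(Oc2ccc(-c3cc(=O)c4c(O)cc(OCc5ccccc5)cc4o3)cc2)c(OCc2ccccc2)c1)c1ccc(OC(=O)OCc2ccccc2)cc1)OC(=O)C(F)(F)F | intermediate
26 | benzyl 4-[(2S)-5,7-bis(benzyloxy)-6-[4-(7-benzyloxy-5-hydroxy-4-oxo-4H-chromen-2-yl)phenoxy]-4-oxochroman-2-yl]phenyl carbonate | O=C1C[C@@H](c2ccc(OC(=O)OCc3ccccc3)cc2)Oc2cc(OCc3ccccc3)c(Oc3ccc(-c4cc(=O)c5c(O)cc(OCc6ccccc6)cc5o4)cc3)c(OCc3ccccc3)c21 | intermediate
27 | (2S)-5,7-dihydroxy-6-[4-(5,7-dihydroxy-4-oxo-4H-chromen-2-yl)phenoxy]-2-(4-hydroxyphenyl)chroman-4-one (CNP0206535.1) | O=C1C[C@@H](c2ccc(O)cc2)Oc2cc(O)c(Oc3ccc(-c4cc(=O)c5c(O)cc(O)cc5o4)cc3)c(O)c21 | target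

**Step count**

Total: 17 steps. Longest linear sequence: 14 steps (steps 1 to 10, then 14 to 17); the hydroxy ester 21 is made in 3 steps (11 to 13).

**Steps most likely to fail**

Step 7 (key step). The folding may leave the Claisen course: aldol closure of C2 onto C7 to a resorcylate, lactonisation to a 4-hydroxy-2-pyrone, hydrolysis of the ester before ring closure, or conjugate addition to the styryl ketone. The fallback buys flavone ring A as an arene instead of folding it and sets out from aldehyde 6. 2,4,6-Trihydroxyacetophenone is benzylated at its non-chelated para hydroxyl (BnBr, K2CO3, acetone) to 1-[4-(benzyloxy)-2,6-dihydroxyphenyl]ethanone F1. Claisen–Schmidt condensation of F1 with 6 (KOH, EtOH–H2O, rt) should give (E)-1-[4-(benzyloxy)-2,6-dihydroxyphenyl]-3-{4-[2,6-bis(benzyloxy)-4-(methoxymethoxy)phenoxy]phenyl}prop-2-en-1-one F2. Under the conditions of step 8 (I2, pyridine, 90 °C) F2 closes to rac-7-(benzyloxy)-2-{4-[2,6-bis(benzyloxy)-4-(methoxymethoxy)phenoxy]phenyl}-5-hydroxychroman-4-one F3, which is dehydrogenated in the same flask to 15, where the route is rejoined; steps 5 to 9 are then not needed.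

Step 14. The activated alcohol may undergo β-elimination to the cinnamate, or partial ionisation at the benzylic carbon may erode the configuration; elimination and re-addition of the phenol in step 16 would erode it in the same way. The fallback sets the stereocentre by asymmetric conjugate addition, with no substitution at a benzylic carbon, and sets out from phenol 16. Friedel–Crafts acetylation ortho to the free hydroxyl (Ac2O, BF3·OEt2, CH2Cl2, 0 °C → rt, aqueous work-up) gives 2-{4-[3-acetyl-2,6-bis(benzyloxy)-4-hydroxyphenoxy]phenyl}-7-(benzyloxy)-5-hydroxy-4H-chromen-4-one F4. Heating with DMF dimethyl acetal (toluene, 90 °C) gives the (E)-3-(dimethylamino)prop-2-enoyl analogue (enaminone) F5, which dilute HCl closes to 5,7-bis(benzyloxy)-6-[4-(7-benzyloxy-5-hydroxy-4-oxo-4H-chromen-2-yl)phenoxy]-4H-chromen-4-one F6. Asymmetric 1,4-addition of 4-(benzyloxy)phenylboronic acid to the unsubstituted chromone C2=C3 bond ([Rh(OH)(cod)]2, an axially chiral MeO-BIPHEP-type bisphosphine, toluene–H2O) follows, with the ligand antipode that gives the 2S adduct fixed beforehand on a simple 5,7-dialkoxychromone; the 2-aryl-substituted flavone unit should not react. This should give (2S)-5,7-bis(benzyloxy)-2-[4-(benzyloxy)phenyl]-6-[4-(7-benzyloxy-5-hydroxy-4-oxo-4H-chromen-2-yl)phenoxy]chroman-4-one F7, and hydrogenolysis as in step 17 returns to the route at 27; steps 11 to 16 are then not needed.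

Step 6. Trianion formation may be incomplete, proton transfer from the acidic methylene groups may quench the terminal carbanion, the carbanion may add in a conjugate sense to the enamide, or the product may cyclise during the quench. The fallback builds the chain in two stages with the ester introduced last and sets out from amide 8. Acylation of the dilithium dianion of acetylacetone (LiN(i-Pr)2, 2 equiv, THF, −78 → 0 °C) with 8 gives (E)-8-{4-[2,6-bis(benzyloxy)-4-(methoxymethoxy)phenoxy]phenyl}oct-7-ene-2,4,6-trione F8. Its trilithium trianion (LiN(i-Pr)2, 3 equiv) is carboxylated at the terminal carbon with CO2 to (E)-9-{4-[2,6-bis(benzyloxy)-4-(methoxymethoxy)phenoxy]phenyl}-3,5,7-trioxonon-8-enoic acid F9, and brief treatment with CH2N2 in Et2O at 0 °C gives 11, where the route is rejoined.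

Further compounds
F1 | step 7 | 1-[4-(benzyloxy)-2,6-dihydroxyphenyl]ethanone | CC(=O)c1c(O)cc(OCc2ccccc2)cc1O
F2 | step 7 | (E)-1-[4-(benzyloxy)-2,6-dihydroxyphenyl]-3-{4-[2,6-bis(benzyloxy)-4-(methoxymethoxy)phenoxy]phenyl}prop-2-en-1-one | O=C(/C=C/c1ccc(Oc2c(OCc3ccccc3)cc(OCOC)cc2OCc2ccccc2)cc1)c1c(O)cc(OCc2ccccc2)cc1O
F3 | step 7 | rac-7-(benzyloxy)-2-{4-[2,6-bis(benzyloxy)-4-(methoxymethoxy)phenoxy]phenyl}-5-hydroxychroman-4-one | O=C1CC(c2ccc(Oc3c(OCc4ccccc4)cc(OCOC)cc3OCc3ccccc3)cc2)Oc2cc(OCc3ccccc3)cc(O)c21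
F4 | step 14 | 2-{4-[3-acetyl-2,6-bis(benzyloxy)-4-hydroxyphenoxy]phenyl}-7-(benzyloxy)-5-hydroxy-4H-chromen-4-one | CC(=O)c1c(O)cc(OCc2ccccc2)c(Oc2ccc(-c3cc(=O)c4c(O)cc(OCc5ccccc5)cc4o3)cc2)c1OCc1ccccc1
F5 | step 14 | 7-(benzyloxy)-2-(4-{2,6-bis(benzyloxy)-3-[(E)-3-(dimethylamino)prop-2-enoyl]-4-hydroxyphenoxy}phenyl)-5-hydroxy-4H-chromen-4-one | CN(C)/C=C/C(=O)c1c(O)cc(OCc2ccccc2)c(Oc2ccc(-c3cc(=O)c4c(O)cc(OCc5ccccc5)cc4o3)cc2)c1OCc1ccccc1
F6 | step 14 | 5,7-bis(benzyloxy)-6-[4-(7-benzyloxy-5-hydroxy-4-oxo-4H-chromen-2-yl)phenoxy]-4H-chromen-4-one | O=c1ccoc2cc(OCc3ccccc3)c(Oc3ccc(-c4cc(=O)c5c(O)cc(OCc6ccccc6)cc5o4)cc3)c(OCc3ccccc3)c12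
F7 | step 14 | (2S)-5,7-bis(benzyloxy)-2-[4-(benzyloxy)phenyl]-6-[4-(7-benzyloxy-5-hydroxy-4-oxo-4H-chromen-2-yl)phenoxy]chroman-4-one | O=C1C[C@@H](c2ccc(OCc3ccccc3)cc2)Oc2cc(OCc3ccccc3)c(Oc3ccc(-c4cc(=O)c5c(O)cc(OCc6ccccc6)cc5o4)cc3)c(OCc3ccccc3)c21
F8 | step 6 | (E)-8-{4-[2,6-bis(benzyloxy)-4-(methoxymethoxy)phenoxy]phenyl}oct-7-ene-2,4,6-trione | CC(=O)CC(=O)CC(=O)/C=C/c1ccc(Oc2c(OCc3ccccc3)cc(OCOC)cc2OCc2ccccc2)cc1
F9 | step 6 | (E)-9-{4-[2,6-bis(benzyloxy)-4-(methoxymethoxy)phenoxy]phenyl}-3,5,7-trioxonon-8-enoic acid | OC(=O)CC(=O)CC(=O)CC(=O)/C=C/c1ccc(Oc2c(OCc3ccccc3)cc(OCOC)cc2OCc2ccccc2)cc1
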